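Whatever happens in a closed flask, the fractions of the charge add up to one, so the gap that starting material and target leave between them is material gone on to something I could not read, and that gap gave me a second clock beside the first.

| flask | starting material | protic impurity | catalyst | temperature | remark | time |
|---|---|---|---|---|---|---|
| south | 0.067 M | 2 mM | 0.20 mM | −2 °C | run made earlier |  |
| north | 0.15 M | 2 mM | 0.20 mM | 25 °C | run made earlier |  |
| south-east | 0.10 M | 2 mM | 0.10 mM | −2 °C | run made earlier |  |
| dusk | 0.10 M | 2.00 mM | 0.20 mM |  | at −15 °C until 2.5 min, from then on at 35 °C | 8.0 min |
| winter | 0.10 M | 2.00 mM | 0.20 mM | 35 °C |  | 8.0 min |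
| noon | 0.10 M | 2.00 mM | 0.20 mM | −15 °C |  | 8.0 min |
| autumn | 0.10 M | 2.00 mM | 0.20 mM | 10 °C |  | 8.0 min |

- south (time / min: target / %, starting material / %): 8.00: 21.6, 73.8; 15.0: 36.2, 56.4; 25.0: 45.3, 40.7; 30.0: 49.8, 33.9
- north (time / min: target / %, starting material / %): 2.00: 20.4, 73.6; 4.00: 32.8, 58.1; 6.00: 39.2, 45.6; 8.00: 38.6, 39.3
- south-east (time / min: target / %, starting material / %): 2.50: 3.6, 92.2; 5.00: 8.7, 90.8; 12.0: 17.0, 80.2; 30.0: 35.6, 58.9

(scatter of a reading: 1 percentage point)

* the flask with the highest amount of target, in percent of the starting material charged ("all alike" if they lie within 1.5 percentage points) (dusk / winter / noon / autumn / all alike)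
* final target, as a percentage of the starting material charged, in dusk
* final target, as a percentage of the starting material charged, in winter
* final target, as a percentage of the starting material charged, in noon
* final target, as a percentage of the starting material charged, in autumn

- the earlier runs were read with a standard deviation of 1 percentage point

I built a ladder of rates. The protic impurity stood lowest: its charge is 2.00% of the starting material, a small early debt that I set aside. Next came the making of target. With the same catalyst charge, the south run lost starting material with a half-life of 19.6 min at −2 °C, and the north run with 4.52 min at 25 °C, so the asked 8.0 min is shorter than the cold value and longer than the warm one.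

The top rung was the using of target. If making goes with starting material and using with target, target stops rising when target over starting material reaches the using half-life over the making half-life. In the south run, the starting material lost over the gap gained, times mean target over mean starting material, gave that ratio as 2.55, a reading with wide scatter, so using there took 49.9 min. The target readings of the north run stalled between 6.00 min and 8.00 min, at a ratio read as 0.916, so control had changed hands by then. Taking the logarithm of the ratio as straight in temperature, I got 0.628 at 35 °C, and this crossing ratio, target over starting material when making and using balance, is what I carried; at 10 °C it is 1.62.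

So I expected winter and dusk to stall with less target than starting material, and autumn to be still rising at the end and to lead. The forecast said autumn, with dusk 29%, winter 25%, noon 10% and autumn 32%: “Autumn probably leads, but narrowly”.

The flasks gave autumn, with dusk 29.9%, winter 29.0%, noon 11.1% and autumn 35.3%.

    target + catalyst ⇌ isomer of the product + catalyst, rate k1*[catalyst]*[target] forward; the back reaction follows from the equilibrium constant (K = 1.60, k = 18.0 M⁻¹ s⁻¹, Ea = 50.0 kJ mol⁻¹, ΔH = −31.0 kJ mol⁻¹)
    starting material + catalyst ⇌ target + catalyst, rate k2*[starting material]*[catalyst] forward; the back reaction follows from the equilibrium constant (K = 0.900, k = 21.0 M⁻¹ s⁻¹, Ea = 37.0 kJ mol⁻¹, ΔH = −76.0 kJ mol⁻¹)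
    starting material + protic impurity → quenched substrate (k = 2.10 M⁻¹ s⁻¹, Ea = 37.0 kJ mol⁻¹)
    (constants at 35 °C)

Autumn's lead over dusk was 5.4 points, wider than the margin of 1.5 points. Winter passed my 0.628 between two readings: its ratio was 0.566 at 4.00 min and 0.724 at 8.00 min, while target went from 29.8% to 29.0%. Part of what holds winter down lies in two ways out of target acting together: without the passing into the isomer of the product winter ends at 45.8%, and without the way back to starting material at 43.9%. Dusk ended at a ratio of 0.649, just past balance, with target made 0.927 times as fast as it was used up at 8.00 min. Read at 20 min, dusk should stand beyond 0.628 with less target; it stands at 0.861, with 26.9% target against 29.9% at 8.0 min.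

The readings were computed with constants of no real substance, noise included.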